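## Retrosynthetic overview
1. Target 16 is (R)-2-(4-allyl-2,6-dimethoxyphenoxy)-3-(3,4,5-trimethoxyphenyl)propan-1-ol. Its CH2OH comes from the N-acyl oxazolidinone 14 by reductive removal of the auxiliary.
2. The benzylic CH2 of 14 comes from the benzylic carbinol of aldol adduct 12 by ionic deoxygenation, which leaves the O-bearing stereocentre untouched.
3. Key disconnection: the bond between the benzylic carbon and the O-bearing carbon. It is made by an intermolecular Evans boron aldol of aryloxyacetyl imide 8 with 3,4,5-trimethoxybenzaldehyde 9, and this step sets the only stereocentre that survives.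
4. 8 comes from acid 5 and (R)-4-benzyl-1,3-oxazolidin-2-one 6. 5 comes from 4-allyl-2,6-dimethoxyphenol 1 and ethyl bromoacetate 2 by Williamson ether synthesis and saponification.
5. No ring is formed. Both benzene rings and the oxazolidinone ring are bought, and the oxazolidinone is recovered in the last step.

Assumption: 4-allyl-2,6-dimethoxyphenol (methoxyeugenol, a flavour chemical) is taken as a bought starting material.

## Route

Step 1
Reactants: 1 4-allyl-2,6-dimethoxyphenol; 2 ethyl bromoacetate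
Product: 3 ethyl 2-(4-allyl-2,6-dimethoxyphenoxy)acetate
Conditions: K2CO3 (2 equiv), acetone, reflux, 12 h
Reagents that add atoms: none
Why: Williamson ether synthesis, in which the phenol oxygen under K2CO3 displaces bromide from the unhindered, activated α-bromo ester by SN2, and the base is too weak to move the allyl double bond into conjugation.

Step 2
Reactants: 3 ethyl 2-(4-allyl-2,6-dimethoxyphenoxy)acetate
Product: 5 2-(4-allyl-2,6-dimethoxyphenoxy)acetic acid, via lithium carboxylate 4 (not isolated)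
Conditions: LiOH·H2O (2 equiv), THF/H2O 3:1, rt, 3 h; then 1 M HCl to pH 2
Reagents that add atoms: lithium hydroxide [Li+].[OH-]
Why: Ester saponification is made irreversible by carboxylate formation, and neither the aryl ethers nor the allyl group react with aqueous LiOH or dilute HCl.

Step 3
Reactants: 5 2-(4-allyl-2,6-dimethoxyphenoxy)acetic acid; 6 (R)-4-benzyl-1,3-oxazolidin-2-one
Product: 8 (R)-3-[2-(4-allyl-2,6-dimethoxyphenoxy)acetyl]-4-benzyl-1,3-oxazolidin-2-one, via mixed pivalic anhydride 7 (not isolated)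
Conditions: PivCl (1.05 equiv), Et3N (2.5 equiv), THF, −20 °C, 1 h; then 6, LiCl (1.1 equiv), −20 °C → rt, 12 h
Reagents that add atoms: pivaloyl chloride CC(C)(C)C(=O)Cl (its acyl group sits in 7 only and is gone in 8)
Why: N-acylation through a mixed anhydride, in which the tert-butyl group steers attack to the more electrophilic aryloxyacetyl carbonyl, LiCl/Et3N activate the carbamate N–H without a strong base, and the bought auxiliary stereocentre is untouched.

Step 4
Reactants: 8 (R)-3-[2-(4-allyl-2,6-dimethoxyphenoxy)acetyl]-4-benzyl-1,3-oxazolidin-2-one; 9 3,4,5-trimethoxybenzaldehyde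
Product: 12 (R)-3-[(2R,3S)-2-(4-allyl-2,6-dimethoxyphenoxy)-3-hydroxy-3-(3,4,5-trimethoxyphenyl)propanoyl]-4-benzyl-1,3-oxazolidin-2-one, via (Z)-boron enolate 10 (not isolated), via boron aldolate 11 (not isolated)
Conditions: Bu2BOTf (1.2 equiv), Et3N (1.4 equiv), CH2Cl2, 0 °C, 45 min; −78 °C, 9 (1.1 equiv), −78 → 0 °C; then pH 7 buffer, MeOH, 30% H2O2, 0 °C; chromatography and recrystallisation to a single diastereomer
Reagents that add atoms: dibutylboron triflate CCCCB(CCCC)OS(=O)(=O)C(F)(F)F (its Bu2B group sits in 10 and 11 only and is gone in 12)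
Why: Evans syn aldol reaction, in which soft enolisation gives only the (Z)-boron enolate and this adds to the aldehyde through a chair Zimmerman–Traxler transition state on the face away from the benzyl group of the dipole-opposed (R)-auxiliary, setting C2 as R (the lasting stereocentre) and C3 as S (erased in step 5).

Step 5
Reactants: 12 the (2R,3S)-aldol adduct
Product: 14 (R)-3-[(2R)-2-(4-allyl-2,6-dimethoxyphenoxy)-3-(3,4,5-trimethoxyphenyl)propanoyl]-4-benzyl-1,3-oxazolidin-2-one, via benzylic cation 13 (not isolated)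
Conditions: Et3SiH (6 equiv), TFA/CH2Cl2 1:3, 0.05 M, 0 °C → rt
Reagents that add atoms: none
Why: Ionic hydrogenation (Kursanov–Parnes type), in which TFA ionises only the electron-rich benzylic alcohol and excess Et3SiH traps the cation by hydride transfer, while C2 is not a reacting centre and stays R, a monosubstituted alkene is neither protonated nor reduced here, and any proton loss would give a conjugated enoyl imide that is not reduced and so cannot erode the ee.

Step 6
Reactants: 14 the (2R)-imide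
Product: 16 (R)-2-(4-allyl-2,6-dimethoxyphenoxy)-3-(3,4,5-trimethoxyphenyl)propan-1-ol, via (R)-aldehyde 15 (not isolated)
Conditions: LiBH4 (2.5 equiv), MeOH (2.5 equiv), THF, 0 °C, 2 h; then sat. aq. NH4Cl
Reagents that add atoms: none
Why: Reductive cleavage of an N-acyl oxazolidinone, in which hydride adds to the more electrophilic exocyclic carbonyl, the auxiliary leaves, and the aldehyde is reduced at once, so the α-stereocentre has no time to epimerise and the allyl group and aryl ethers are inert to borohydride.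

## Compound list
1 | 4-allyl-2,6-dimethoxyphenol | C=CCc1cc(OC)c(O)c(OC)c1 | starting material
2 | ethyl bromoacetate | CCOC(=O)CBr | starting material
3 | ethyl 2-(4-allyl-2,6-dimethoxyphenoxy)acetate | C=CCc1cc(OC)c(OCC(=O)OCC)c(OC)c1 | intermediate
4 | lithium 2-(4-allyl-2,6-dimethoxyphenoxy)acetate | C=CCc1cc(OC)c(OCC(=O)[O-])c(OC)c1.[Li+] | intermediate (not isolated)
5 | 2-(4-allyl-2,6-dimethoxyphenoxy)acetic acid | C=CCc1cc(OC)c(OCC(=O)O)c(OC)c1 | intermediate
6 | (R)-4-benzyl-1,3-oxazolidin-2-one | O=C1N[C@H](Cc2ccccc2)CO1 | starting material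
7 | 2-(4-allyl-2,6-dimethoxyphenoxy)acetic pivalic anhydride | C=CCc1cc(OC)c(OCC(=O)OC(=O)C(C)(C)C)c(OC)c1 | intermediate (not isolated)
8 | (R)-3-[2-(4-allyl-2,6-dimethoxyphenoxy)acetyl]-4-benzyl-1,3-oxazolidin-2-one | C=CCc1cc(OC)c(OCC(=O)N2[C@H](Cc3ccccc3)COC2=O)c(OC)c1 | intermediate
9 | 3,4,5-trimethoxybenzaldehyde | COc1cc(C=O)cc(OC)c1OC | starting material
10 | (Z)-dibutylboron enolate of 8 | CCCCB(CCCC)O/C(N1[C@H](Cc2ccccc2)COC1=O)=C\Oc1c(OC)cc(CC=C)cc1OC | intermediate (not isolated)
11 | dibutylboron (2R,3S)-aldolate | C=CCc1cc(OC)c(O[C@@H](C(=O)N2[C@H](Cc3ccccc3)COC2=O)[C@@H](OB(CCCC)CCCC)c4cc(OC)c(OC)c(OC)c4)c(OC)c1 | intermediate (not isolated)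
12 | (R)-3-[(2R,3S)-2-(4-allyl-2,6-dimethoxyphenoxy)-3-hydroxy-3-(3,4,5-trimethoxyphenyl)propanoyl]-4-benzyl-1,3-oxazolidin-2-one | C=CCc1cc(OC)c(O[C@@H](C(=O)N2[C@H](Cc3ccccc3)COC2=O)[C@@H](O)c4cc(OC)c(OC)c(OC)c4)c(OC)c1 | intermediate
13 | C3 benzylic cation from 12, C2 configuration unchanged | C=CCc1cc(OC)c(O[C@@H](C(=O)N2[C@H](Cc3ccccc3)COC2=O)[CH+]c4cc(OC)c(OC)c(OC)c4)c(OC)c1 | intermediate (not isolated)
14 | (R)-3-[(2R)-2-(4-allyl-2,6-dimethoxyphenoxy)-3-(3,4,5-trimethoxyphenyl)propanoyl]-4-benzyl-1,3-oxazolidin-2-one | C=CCc1cc(OC)c(O[C@@H](C(=O)N2[C@H](Cc3ccccc3)COC2=O)Cc4cc(OC)c(OC)c(OC)c4)c(OC)c1 | intermediate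
15 | (R)-2-(4-allyl-2,6-dimethoxyphenoxy)-3-(3,4,5-trimethoxyphenyl)propanal | C=CCc1cc(OC)c(O[C@@H](C=O)Cc2cc(OC)c(OC)c(OC)c2)c(OC)c1 | intermediate (not isolated)
16 | (R)-2-(4-allyl-2,6-dimethoxyphenoxy)-3-(3,4,5-trimethoxyphenyl)propan-1-ol | C=CCc1cc(OC)c(O[C@@H](CO)Cc2cc(OC)c(OC)c(OC)c2)c(OC)c1 | target

## Count and risks
Total step count: 6. Longest linear sequence: 6 (1 → 3 → 5 → 8 → 12 → 14 → 16).

**Step 4 (aldol).**
- Risk: the boron Lewis acid may be tied up by the many ether oxygens, so enolisation of the bulky aryloxyacetyl imide stays incomplete. The adduct may also revert on work-up.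
- Fallback: make the C–O bond at the stereocentre instead of the C–C bond. It sets out from phenol 1 and comes back to the route at 16.
- Bought 5-bromo-1,2,3-trimethoxybenzene is turned with Mg in THF into 3,4,5-trimethoxyphenylmagnesium bromide F1. This opens bought (S)-tert-butyldimethylsilyl glycidyl ether at its terminal carbon (10 mol% CuI, THF, −30 → 0 °C; NH4Cl quench) without touching the stereocentre. The product is (S)-1-(tert-butyldimethylsilyloxy)-3-(3,4,5-trimethoxyphenyl)propan-2-ol F2.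
- A Mitsunobu reaction of F2 with 1 (PPh3, DIAD, toluene, 0 °C → rt) inverts the carbinol carbon. It gives (R)-tert-butyl[2-(4-allyl-2,6-dimethoxyphenoxy)-3-(3,4,5-trimethoxyphenyl)propoxy]dimethylsilane F3. Bu4NF in THF then frees 16.

**Step 5 (ionic deoxygenation).**
- Risk: the cation is flanked by an acyl and an aryloxy group, so ionisation may be slow. Friedel–Crafts capture by the electron-rich rings or addition of TFA to the allyl group may then compete.
- Fallback: avoid the carbinol altogether and form the same C–C bond by auxiliary-controlled enolate alkylation. The chelated sodium enolate is attacked on the face opposite to the one used in the boron aldol, so the enantiomeric auxiliary is needed. It sets out from acid 5 and comes back to the route at 16.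
- 5 is activated as 7 exactly as in step 3 and coupled with bought (S)-4-benzyl-1,3-oxazolidin-2-one (LiCl, Et3N). This gives (S)-3-[2-(4-allyl-2,6-dimethoxyphenoxy)acetyl]-4-benzyl-1,3-oxazolidin-2-one F4.
- NaN(SiMe3)2 in THF at −78 °C gives the chelated sodium (Z)-enolate F5. It is alkylated with bought 3,4,5-trimethoxybenzyl bromide (−78 → −40 °C) away from the benzyl group. The product is (S)-3-[(2R)-2-(4-allyl-2,6-dimethoxyphenoxy)-3-(3,4,5-trimethoxyphenyl)propanoyl]-4-benzyl-1,3-oxazolidin-2-one F6.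
- LiBH4/MeOH as in step 6 then gives 16 through 15.

**Step 6 (reductive cleavage).**
- Risk: the acyl group is α-branched and carries a bulky aryloxy group, so hydride may attack the ring carbonyl and open the oxazolidinone instead.
- Fallback: separate cleavage from reduction. It sets out from 14 and comes back to the route at 16.
- LiOH/H2O2 in THF/H2O at 0 °C is used because hydroperoxide attacks the exocyclic carbonyl even of hindered imides. It gives lithium (R)-2-(4-allyl-2,6-dimethoxyphenoxy)-3-(3,4,5-trimethoxyphenyl)propaneperoxoate F7. Na2SO3 reduces this, and acidification gives (R)-2-(4-allyl-2,6-dimethoxyphenoxy)-3-(3,4,5-trimethoxyphenyl)propanoic acid F8.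
- Isobutyl chloroformate and N-methylmorpholine (THF, −15 °C) give the isobutyl carbonic mixed anhydride F9. NaBH4 in THF/H2O reduces it through 15 to 16. Borane is avoided because of the allyl group.

## Further compounds
F1 | step 4 | 3,4,5-trimethoxyphenylmagnesium bromide | COc1cc([Mg]Br)cc(OC)c1OC
F2 | step 4 | (S)-1-(tert-butyldimethylsilyloxy)-3-(3,4,5-trimethoxyphenyl)propan-2-ol | O[C@H](CO[Si](C)(C)C(C)(C)C)Cc1cc(OC)c(OC)c(OC)c1
F3 | step 4 | (R)-tert-butyl[2-(4-allyl-2,6-dimethoxyphenoxy)-3-(3,4,5-trimethoxyphenyl)propoxy]dimethylsilane | C=CCc1cc(OC)c(O[C@@H](CO[Si](C)(C)C(C)(C)C)Cc2cc(OC)c(OC)c(OC)c2)c(OC)c1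
F4 | step 5 | (S)-3-[2-(4-allyl-2,6-dimethoxyphenoxy)acetyl]-4-benzyl-1,3-oxazolidin-2-one | C=CCc1cc(OC)c(OCC(=O)N2[C@@H](Cc3ccccc3)COC2=O)c(OC)c1
F5 | step 5 | sodium (Z)-enolate of F4 | [Na+].[O-]/C(N1[C@@H](Cc2ccccc2)COC1=O)=C\Oc1c(OC)cc(CC=C)cc1OC
F6 | step 5 | (S)-3-[(2R)-2-(4-allyl-2,6-dimethoxyphenoxy)-3-(3,4,5-trimethoxyphenyl)propanoyl]-4-benzyl-1,3-oxazolidin-2-one | C=CCc1cc(OC)c(O[C@@H](C(=O)N2[C@@H](Cc3ccccc3)COC2=O)Cc4cc(OC)c(OC)c(OC)c4)c(OC)c1
F7 | step 6 | lithium (R)-2-(4-allyl-2,6-dimethoxyphenoxy)-3-(3,4,5-trimethoxyphenyl)propaneperoxoate | C=CCc1cc(OC)c(O[C@@H](C(=O)O[O-])Cc2cc(OC)c(OC)c(OC)c2)c(OC)c1.[Li+]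
F8 | step 6 | (R)-2-(4-allyl-2,6-dimethoxyphenoxy)-3-(3,4,5-trimethoxyphenyl)propanoic acid | C=CCc1cc(OC)c(O[C@@H](C(=O)O)Cc2cc(OC)c(OC)c(OC)c2)c(OC)c1
F9 | step 6 | (R)-2-(4-allyl-2,6-dimethoxyphenoxy)-3-(3,4,5-trimethoxyphenyl)propanoic isobutyl carbonic anhydride | C=CCc1cc(OC)c(O[C@@H](C(=O)OC(=O)OCC(C)C)Cc2cc(OC)c(OC)c(OC)c2)c(OC)c1
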